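**Plan**
1. Cuts: the diaryl ether bond between C3′ of ring A and the oxygen on C8 of the isocoumarin (ring A numbered C1′ = carboxyl-bearing carbon, C2′ = side-chain carbon, C3′ = ether carbon); the benzylic CH2–C(=O) bond of the 2-oxoheptyl chain; and, in pyranone ring C (C1, O2, C3, C4, C4a, C8a), the O2–C3 and C3=C4 bonds.
2. Enabling feature: in ring C the C3=C4 double bond joins benzylic C4 to C3, which carries both the pentyl chain and the ring oxygen O2. C3 with its chain is therefore a hexanoyl unit, C4 a benzylic ylide carbon and O2 an ortho-carboxylate oxygen.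
3. Isocoumarin half, forward: ring B is bought as 5,7-dimethoxyphthalide and opened to the phosphonium acid; ring C is closed by acylation and intramolecular Wittig olefination; the C8 methyl ether is then removed by chelation.
4. Ring A half, forward: orsellinic acid is tribenzylated, acylated at the lateral methyl group with a second hexanoyl unit, ketalised and iodinated at C3′.
5. Union and release: CuI-catalysed aryl ether coupling joins the halves; hydrogenolysis and aqueous acid unmask the acid, the two phenols and the ketone.
6. Stereochemistry: the target has no stereocentre and no configured double bond, so nothing has to be set.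

Key step: step 2

Assumption: 5,7-dimethoxyphthalide, orsellinic acid and N-methoxy-N-methylhexanamide are taken as catalogue chemicals, and the target is made as the open keto acid drawn in its SMILES.

**Step 1**
Reactants: 1 5,7-dimethoxyphthalide; 2 triphenylphosphine hydrobromide
Product: 3 (2-carboxy-3,5-dimethoxybenzyl)triphenylphosphonium bromide
Conditions: neat melt, 170–180 °C, N2; trituration with MeCN/Et2O
Reagents that add atoms: none
Why: Protonation of the lactone carbonyl should let triphenylphosphine open the phthalide by SN2 attack at the benzylic CH2–O carbon (phosphine alkylation with O-alkyl cleavage of a lactone), the standard entry to (2-carboxybenzyl)phosphonium salts.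

**Step 2**
Reactants: 3 (2-carboxy-3,5-dimethoxybenzyl)triphenylphosphonium bromide; 4 hexanoyl chloride
Product: 6 6,8-dimethoxy-3-pentylisocoumarin, via mixed anhydride ylide 5 (not isolated)
Conditions: Et3N (4 equiv), toluene, reflux
Reagents that add atoms: none
Why: Et3N first ionises the carboxylic acid of 3, the carboxylate is O-acylated by hexanoyl chloride (forming O2–C3), and deprotonation of the benzylic phosphonium then gives the ylide 5. The ylide carbon (future C4) adds to the aliphatic anhydride carbonyl and the oxaphosphetane collapses with loss of Ph3P=O, which creates C3=C4. The closest known reaction type is the intramolecular Wittig olefination of an ester or anhydride carbonyl (acyl-Wittig), established for 3-substituted isocoumarins from (2-carboxybenzyl)phosphonium salts and acid chlorides. Ring C closes in a 6-exo-trig sense (ylide carbon onto the exocyclic C=O of the hexanoyl unit) and the elimination then places the double bond inside the ring; no stereocentre is formed. The step needs selectivity between the two anhydride carbonyls and O- over C-acylation: attack at the aliphatic carbonyl runs through a six-membered array while attack at the aroyl carbonyl would need a four-membered one, and the much more acidic CO2H is acylated before an appreciable amount of ylide exists. The two methoxy groups are spectators, the C8 one being placed for the chelation-controlled cleavage that follows.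

**Step 3**
Reactants: 6 6,8-dimethoxy-3-pentylisocoumarin
Product: 7 8-hydroxy-6-methoxy-3-pentylisocoumarin
Conditions: BCl3 (1.2 equiv), CH2Cl2, −78 → 0 °C; aqueous work-up
Reagents that add atoms: none
Why: BCl3 should bind the lactone carbonyl and the peri C8 oxygen in a six-membered chelate, so chloride removes only that methyl group (chelation-controlled Lewis acid demethylation) while the unchelated C6 methyl ether stays.

**Step 4**
Reactants: 8 orsellinic acid (2,4-dihydroxy-6-methylbenzoic acid)
Product: 9 benzyl 2,4-bis(benzyloxy)-6-methylbenzoate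
Conditions: BnBr (3.5 equiv), K2CO3, DMF, rt → 60 °C
Reagents that add atoms: benzyl bromide, BrCc1ccccc1
Why: Carboxylate alkylation and Williamson etherification of both phenols (warming for the hydrogen-bonded ortho hydroxyl) install three benzyl groups that tolerate the amide base, Lewis acid, iodination and coupling steps ahead and can be removed without base.

**Step 5**
Reactants: 9 benzyl 2,4-bis(benzyloxy)-6-methylbenzoate; 10 N-methoxy-N-methylhexanamide
Product: 11 benzyl 2,4-bis(benzyloxy)-6-(2-oxoheptyl)benzoate
Conditions: LiN(iPr)2 (LDA, 2.1 equiv), THF, −78 °C; then 10, −78 °C; saturated NH4Cl quench at −78 °C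
Reagents that add atoms: none
Why: The amide base removes a proton from the methyl group ortho to the ester (lateral lithiation of an o-toluate), and the benzylic anion is acylated once by the Weinreb amide, whose chelated tetrahedral adduct prevents over-addition and releases the ketone only on the cold quench.

**Step 6**
Reactants: 11 benzyl 2,4-bis(benzyloxy)-6-(2-oxoheptyl)benzoate
Product: 12 benzyl 2,4-bis(benzyloxy)-6-[(2-pentyl-1,3-dioxolan-2-yl)methyl]benzoate
Conditions: TMSOCH2CH2OTMS (3 equiv), TMSOTf (5 mol%), CH2Cl2, −78 → −20 °C; pyridine quench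
Reagents that add atoms: 1,2-bis(trimethylsilyloxy)ethane, C[Si](C)(C)OCCO[Si](C)(C)C
Why: Noyori ketalisation, driven by formation of hexamethyldisiloxane, works cold and aprotic, so the ketone is masked without enol lactonisation onto the benzyl ester; the ketal is needed to stop enolate O-arylation (benzofuran formation) once an ortho iodide and copper are present.

**Step 7**
Reactants: 12 benzyl 2,4-bis(benzyloxy)-6-[(2-pentyl-1,3-dioxolan-2-yl)methyl]benzoate
Product: 13 benzyl 4,6-bis(benzyloxy)-3-iodo-2-[(2-pentyl-1,3-dioxolan-2-yl)methyl]benzoate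
Conditions: NIS (1.1 equiv), TFA (10 mol%), dry MeCN, 0 °C → rt
Reagents that add atoms: N-iodosuccinimide, O=C1CCC(=O)N1I
Why: Electrophilic aromatic iodination of 2,4-dialkoxy-6-alkylbenzoates goes to the carbon para to one alkoxy group and flanked by the other alkoxy group and the alkyl chain (C3′), not to the position wedged between the two alkoxy groups, and the ketal survives because the medium is anhydrous.

**Step 8**
Reactants: 13 benzyl 4,6-bis(benzyloxy)-3-iodo-2-[(2-pentyl-1,3-dioxolan-2-yl)methyl]benzoate; 7 8-hydroxy-6-methoxy-3-pentylisocoumarin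
Product: 14 benzyl 4,6-bis(benzyloxy)-3-[(6-methoxy-1-oxo-3-pentyl-1H-isochromen-8-yl)oxy]-2-[(2-pentyl-1,3-dioxolan-2-yl)methyl]benzoate
Conditions: CuI (20 mol%), picolinic acid (40 mol%), K3PO4 (2 equiv), dry DMSO, 90 °C
Reagents that add atoms: none
Why: Ullmann-type diaryl ether synthesis with a picolinate-ligated copper phenoxide is the catalyst system developed for ortho-substituted partners, and the dry phosphate base leaves the lactone, the benzyl ester and the ketal intact.

**Step 9**
Reactants: 14 benzyl 4,6-bis(benzyloxy)-3-[(6-methoxy-1-oxo-3-pentyl-1H-isochromen-8-yl)oxy]-2-[(2-pentyl-1,3-dioxolan-2-yl)methyl]benzoate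
Product: 16 β-collatolic acid, via ketal acid 15 (not isolated)
Conditions: H2 (1 atm), Pd/C (10% Pd on carbon), THF, rt, stopped after uptake of 3 equiv; filter; then TFA–H2O–THF (2:1:4), rt
Reagents that add atoms: water, O
Why: Hydrogenolysis cleaves the two aryl benzyl ethers and the benzyl ester faster than it saturates the conjugated, trisubstituted C3=C4 bond of the isocoumarin, and acid-catalysed acetal hydrolysis in the aqueous TFA then frees the ketone without touching the lactone, the methyl ether or the diaryl ether.

**Compound list**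
1 | 5,7-dimethoxyphthalide | COc1cc2COC(=O)c2c(OC)c1 | starting material
2 | triphenylphosphine hydrobromide | Br.c1ccc(cc1)P(c1ccccc1)c1ccccc1 | starting material
3 | (2-carboxy-3,5-dimethoxybenzyl)triphenylphosphonium bromide | [Br-].COc1cc(C[P+](c2ccccc2)(c2ccccc2)c2ccccc2)c(C(=O)O)c(OC)c1 | intermediate
4 | hexanoyl chloride | CCCCCC(Cl)=O | starting material
5 | mixed anhydride ylide: hexanoic 2,4-dimethoxy-6-[(triphenylphosphoranylidene)methyl]benzoic anhydride | CCCCCC(=O)OC(=O)c1c(OC)cc(OC)cc1C=P(c1ccccc1)(c1ccccc1)c1ccccc1 | intermediate (not isolated)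
6 | 6,8-dimethoxy-3-pentylisocoumarin (6,8-dimethoxy-3-pentyl-1H-isochromen-1-one) | CCCCCc1cc2cc(OC)cc(OC)c2c(=O)o1 | intermediate
7 | 8-hydroxy-6-methoxy-3-pentylisocoumarin | CCCCCc1cc2cc(OC)cc(O)c2c(=O)o1 | intermediate
8 | orsellinic acid (2,4-dihydroxy-6-methylbenzoic acid) | Cc1cc(O)cc(O)c1C(=O)O | starting material
9 | benzyl 2,4-bis(benzyloxy)-6-methylbenzoate | Cc1cc(OCc2ccccc2)cc(OCc2ccccc2)c1C(=O)OCc1ccccc1 | intermediate
10 | N-methoxy-N-methylhexanamide | CCCCCC(=O)N(C)OC | starting material
11 | benzyl 2,4-bis(benzyloxy)-6-(2-oxoheptyl)benzoate | CCCCCC(=O)Cc1cc(OCc2ccccc2)cc(OCc2ccccc2)c1C(=O)OCc1ccccc1 | intermediate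
12 | benzyl 2,4-bis(benzyloxy)-6-[(2-pentyl-1,3-dioxolan-2-yl)methyl]benzoate | CCCCCC1(Cc2cc(OCc3ccccc3)cc(OCc3ccccc3)c2C(=O)OCc2ccccc2)OCCO1 | intermediate
13 | benzyl 4,6-bis(benzyloxy)-3-iodo-2-[(2-pentyl-1,3-dioxolan-2-yl)methyl]benzoate | CCCCCC1(Cc2c(I)c(OCc3ccccc3)cc(OCc3ccccc3)c2C(=O)OCc2ccccc2)OCCO1 | intermediate
14 | benzyl 4,6-bis(benzyloxy)-3-[(6-methoxy-1-oxo-3-pentyl-1H-isochromen-8-yl)oxy]-2-[(2-pentyl-1,3-dioxolan-2-yl)methyl]benzoate | CCCCCC1(Cc2c(Oc3cc(OC)cc4cc(CCCCC)oc(=O)c34)c(OCc3ccccc3)cc(OCc3ccccc3)c2C(=O)OCc2ccccc2)OCCO1 | intermediate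
15 | ketal acid: 4,6-dihydroxy-3-[(6-methoxy-1-oxo-3-pentyl-1H-isochromen-8-yl)oxy]-2-[(2-pentyl-1,3-dioxolan-2-yl)methyl]benzoic acid | CCCCCC1(Cc2c(Oc3cc(OC)cc4cc(CCCCC)oc(=O)c34)c(O)cc(O)c2C(=O)O)OCCO1 | intermediate (not isolated)
16 | β-collatolic acid: 4,6-dihydroxy-3-[(6-methoxy-1-oxo-3-pentyl-1H-isochromen-8-yl)oxy]-2-(2-oxoheptyl)benzoic acid | CCCCCC(=O)Cc1c(Oc2cc(OC)cc3cc(CCCCC)oc(=O)c23)c(O)cc(O)c1C(=O)O | target

**Totals**
Total step count: 9. Longest linear sequence: 6 steps (steps 4 to 9, from orsellinic acid); the isocoumarin branch contributes steps 1 to 3.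

**Steps most likely to fail**

Step 8. Oxidative addition at the C–I bond, which is flanked on both sides, may be slow, and the chelated, carbonyl-conjugated phenoxide is a weak nucleophile. Protodeiodination, or lactone opening by traces of hydroxide, could then outrun C–O bond formation. The fallback inverts the roles of the partners; it sets out from 7 and 13 and comes back at 14. Phenol 7 would be converted with Tf2O and pyridine in CH2Cl2 at 0 °C into 6-methoxy-1-oxo-3-pentyl-1H-isochromen-8-yl trifluoromethanesulfonate F1, an electrophile activated by the ortho lactone carbonyl. Iodide 13 would undergo Miyaura borylation (B2pin2, PdCl2(dppf), KOAc, dioxane, 90 °C) to benzyl 4,6-bis(benzyloxy)-2-[(2-pentyl-1,3-dioxolan-2-yl)methyl]-3-(4,4,5,5-tetramethyl-1,3,2-dioxaborolan-2-yl)benzoate F2. Oxidation with NaBO3·4H2O in THF–H2O should then give benzyl 4,6-bis(benzyloxy)-3-hydroxy-2-[(2-pentyl-1,3-dioxolan-2-yl)methyl]benzoate F3. A palladium-catalysed C–O coupling of F1 with F3 (Pd(OAc)2, t-BuXPhos, K3PO4, toluene, 100 °C) would give 14, and the route continues with step 9.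

Step 7. The bulky ketal side chain shields C3′, so iodination may be misdirected to the position between the two benzyloxy groups. The acid co-catalyst may also open the ketal and allow iodination next to the ketone. The fallback places the halogen before the side chain is built, where only a methyl group flanks the site; it sets out from 9 and comes back at 13. Treatment of 9 with NIS and catalytic TFA in MeCN should give benzyl 4,6-bis(benzyloxy)-3-iodo-2-methylbenzoate F4. Lateral lithiation with LiN(iPr)2 in THF at −78 °C and acylation with 10 would give benzyl 4,6-bis(benzyloxy)-3-iodo-2-(2-oxoheptyl)benzoate F5. Ketalisation under the conditions of step 6 then gives 13.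

Step 9. Hydrogenolysis may over-reduce, saturating C3=C4 of the isocoumarin before the hindered benzyl ester has been cleaved. The fallback removes the benzyl groups without hydrogen; it sets out from 14 and comes back at 16. The ketal would first be hydrolysed with TFA–H2O–THF at rt to benzyl 4,6-bis(benzyloxy)-3-[(6-methoxy-1-oxo-3-pentyl-1H-isochromen-8-yl)oxy]-2-(2-oxoheptyl)benzoate F6. BCl3 with pentamethylbenzene as cation scavenger (CH2Cl2, −78 °C) should then cleave the two benzyl ethers and the benzyl ester by a Lewis acid pathway that spares the unchelated C6 methyl ether and the enol lactone, giving 16.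

**Further compounds**
F1 | step 8 | 6-methoxy-1-oxo-3-pentyl-1H-isochromen-8-yl trifluoromethanesulfonate | CCCCCc1cc2cc(OC)cc(OS(=O)(=O)C(F)(F)F)c2c(=O)o1
F2 | step 8 | benzyl 4,6-bis(benzyloxy)-2-[(2-pentyl-1,3-dioxolan-2-yl)methyl]-3-(4,4,5,5-tetramethyl-1,3,2-dioxaborolan-2-yl)benzoate | CCCCCC1(Cc2c(B3OC(C)(C)C(C)(C)O3)c(OCc3ccccc3)cc(OCc3ccccc3)c2C(=O)OCc2ccccc2)OCCO1
F3 | step 8 | benzyl 4,6-bis(benzyloxy)-3-hydroxy-2-[(2-pentyl-1,3-dioxolan-2-yl)methyl]benzoate | CCCCCC1(Cc2c(O)c(OCc3ccccc3)cc(OCc3ccccc3)c2C(=O)OCc2ccccc2)OCCO1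
F4 | step 7 | benzyl 4,6-bis(benzyloxy)-3-iodo-2-methylbenzoate | Cc1c(I)c(OCc2ccccc2)cc(OCc2ccccc2)c1C(=O)OCc1ccccc1
F5 | step 7 | benzyl 4,6-bis(benzyloxy)-3-iodo-2-(2-oxoheptyl)benzoate | CCCCCC(=O)Cc1c(I)c(OCc2ccccc2)cc(OCc2ccccc2)c1C(=O)OCc1ccccc1
F6 | step 9 | benzyl 4,6-bis(benzyloxy)-3-[(6-methoxy-1-oxo-3-pentyl-1H-isochromen-8-yl)oxy]-2-(2-oxoheptyl)benzoate | CCCCCC(=O)Cc1c(Oc2cc(OC)cc3cc(CCCCC)oc(=O)c23)c(OCc2ccccc2)cc(OCc2ccccc2)c1C(=O)OCc1ccccc1
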